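Numbering: labdane numbers are used for all bicyclic compounds (ring A = C1–C5 and C10; ring B = C5–C10; C17 = methyl on C8, C18 = oxygenated carbon on C4, C19 = methyl on C4, C20 = methyl on C10, chain C11–C16 on C9). Carvone-derived monocycles are described with the labdane numbers of the atoms they become. "Syn/anti to C20" refers to the face of the axial C20 methyl.

Assumption: the phosphonoacetic acid 25 and the silylated aldehyde 27 are treated as purchasable; if 25 had to be made by hydrolysis of its commercial methyl ester, the count would rise by one step.

## The problem

Compound 30 is a labdane-type diterpenoid ester: a trans-fused decalin with a six-carbon chain ending in a 2-substituted buta-1,3-diene on C9, a tertiary alcohol on C8 and, on C4, an equatorial oxymethyl group (C18) acylated by (Z)-4-hydroxycinnamic acid. Five ring stereocentres must be set, three of them fully substituted (C4, C8, C10). With the axial C20 methyl as reference, the C19 methyl is axial and syn and H5 is anti, but the C9 chain is axial and anti to C20 and the C8 hydroxyl is axial and syn to C20, so chain and hydroxyl are trans-diaxial and the C17 methyl is equatorial. The chain therefore sits in the less stable position: C9 has to be made under kinetic control and must never lie next to a carbonyl group afterwards. The centres can control one another in a chain: C5 directs C10 (alkylation anti to the C5 substituent), the trans relation of the C5 and C10 arms fixes the ring fusion, the axial C20 methyl directs C4 through a 1,3-diaxial contact and biases the faces of ring B, an oxygen on C7 can hand its configuration to C9, and the chair of ring B then decides C8. The diene (acid, electrophiles, radicals), the Z-enoate conjugated to a free phenol (light, base, hydride, nucleophiles) and the tertiary alcohol (acid) will not survive rough treatment and have to arrive last. The feature that opens the route is that ring B with its C17 methyl, C5 and the three-carbon unit C4/C18/C19 is the skeleton of (S)-carvone with the correct C5 configuration: only C20 and C1–C3 are missing, ring A closes with the single bond C3–C4, and the C18 oxygen comes with it if the C4 radical that makes this bond is born from the epoxide of the isopropenyl group.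

## Retrosynthesis

Ester and Z-alkene (30 ⇒ 29 ⇒ 26 + 27; 26 ⇒ 24 + 25). The last bonds cut are the cinnamate C=C bond and the acyl–O18 bond. A Still–Gennari olefination on phosphonoacetate 26 keeps the light- and base-sensitive Z-enoate out of every earlier step. Acylation with a preformed Z-acid would pass it through an activation step in which it can isomerise, and semi-hydrogenation of an arylpropiolate would endanger the diene. Diol 24 is far simpler than 30 and its two hydroxyls are easily told apart (primary C18 against axial tertiary C8). The forward steps must acylate O18 only, give the Z-alkene with aldehyde 27 under kinetic control, and free the phenol of 29 without base.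

Diene (24 ⇒ 23 ⇒ 22). The C12–C13 bond is cut: an sp3–sp2 coupling of primary tosylate 22 with a four-carbon dienyl nucleophile (step 15) brings the whole diene in one step. An enyne metathesis at the same place would cost one step more, and an olefination approach would need a C13 ketone and several steps. Because 22 carries no diene, the electrophilic hydration before it is allowed. The coupling has to tolerate the free C8 hydroxyl; this is safe because O8 and C11 are trans-diaxial, so the alkoxide cannot close an ether onto C12.

C8 (22 ⇒ 21 ⇒ 20 ⇒ 19 ⇒ 18). The C8–O bond is cut by removing water from C7/C8: 22 is the Markovnikov hydration product of the C7=C8 alkene of 20 through organomercurial 21. Oxymercuration is chosen because position (tertiary C8) and configuration (axial hydroxyl by anti, diaxial opening) are decided in the same transition state. Methyl addition to a C8 carbonyl would make C9 epimerisable, and hydroxylation of a C7 enolate would leave a C7 oxygen to be removed. During this step the chain end is a tosylate (from alcohol 19, from ester 18), because a free hydroxyl or an ester on C12 could capture the C8 cation from the wrong face. Compound 20 lacks one stereocentre and the tertiary alcohol.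

C9 (18 ⇒ 17 ⇒ 16). The C9–C11 bond is cut by a [3,3] shift: ester 18 is the Johnson–Claisen product of allylic alcohol 16 through ketene acetal 17. A conjugate addition at C9 would also be axial but would leave a carbonyl oxygen on C7 beside the future tertiary alcohol, costing several steps to remove. An epoxide opening at C9 would be neopentylic and from the wrong face. The rearrangement moves C11 and C12 from O7 to C9 across one face, takes the C7 oxygen out of the ring and leaves the alkene at C7=C8, where the hydration needs it. It asks only that the C7 hydroxyl of 16 lie anti to C20.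

Enone transposition and sulfone removal (16 ⇒ 15 ⇒ 14 ⇒ 13 ⇒ 12 ⇒ 11). Alcohol 16 comes from sulfone 15 by reductive C–S cleavage, placed here because 15 is the first compound after the ring closure with no other reducible group. Compound 15 is the Wharton product (through hydrazone 14) of epoxy ketone 13, made from enone 12 by nucleophilic epoxidation. The hydroperoxide adds axially at C7, anti to C20, and this face becomes the C7 configuration that the Claisen step passes to C9. Compound 12 is the silyl ether of 11; the silyl group keeps O18 silent until step 16.

Ring A, the key disconnection (11 ⇒ 10 ⇒ 9). The C3–C4 bond is cut, leading from decalenone 11 through radical 10 to epoxide 9, used as both C4 epimers. A cationic closure would need an electron-rich acceptor and would not deliver the C18 oxygen; a polar closure with C4 as an enolate carbon gives no clear handle on C4. The radical closure is stereoconvergent, gives C18 as the alcohol and leaves the enone alone. Epoxide 9 is monocyclic with only C5 and C10 set. The forward step must close 6-endo through a chair with the oxymethyl group equatorial.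

Carvone stage (9 ⇒ 8 ⇒ 7 ⇒ 6 ⇒ 5 ⇒ 4; 3 ⇒ 2 ⇒ 1). Epoxide 9 is the peracid epoxide of 8; only the electron-rich isopropenyl alkene reacts. Compound 8 arises from enolate 7 of methylcarvone 6 and bromide 3. Cutting C10–C1 here lets the C5 substituent set C10, since the second electrophile enters anti to it; this fixes the order: methyl first (through dienolate 5 of carvone 4), then the three-carbon arm. Bromide 3 comes from alcohol 2, the Morita–Baylis–Hillman hydroxymethylation product of sulfone 1. The sulfonyl group sits on the central carbon of the allyl unit, which is what makes the later closure 6-endo.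

## Roads not taken

Alternative 1: The cut lies inside the diene: C13=C16 and C14=C15 are both formed by enyne cross-metathesis of terminal alkyne A2 (C12–C13≡C14) with the parent two-carbon alkene over the second-generation Grubbs catalyst, giving silyl ether A1. The reaction is atom-economic, neutral, tolerant of the free tertiary alcohol and places the diene at the very end; A1 is the same compound as 23. For this bond set it is as good as, and arguably more predictable than, the copper-catalysed coupling of step 15. The chosen plan sets against it one step fewer (A2 would first have to be made from 22) and no ruthenium, and it keeps this reaction as the reserve for step 15. As a strategy, however, it is silent on the real difficulty: it presupposes A2, the complete decalin with all five stereocentres including the axial C9 chain and the axial C8 hydroxyl. It is an end-game, not a competitor for the ring-forming plan.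

Alternative 2: Both rings are cut at once, at C5–C10 and C3–C4. On heating, the open-chain triene ester A4 should let its (E)-2-methyl-2-enoate (C4=C5) add to the diene C10=C1–C2=C3 across the four-carbon tether C6–C9, giving the trans-fused octalin ester A3.
- Merits: two rings, two skeletal bonds and three stereocentres (C4, C5, C10) in one step, against one ring, one bond and one lasting centre in the titanium step. The E geometry of the enoate translates directly into the equatorial ester on C4. In ring-forming economy this road is better.
- Weak points: both new bonds end at carbons that become quaternary (C4 and C10). The diene terminus C10 is disubstituted, so one substituent must point into the s-cis diene. The dienophile is a trisubstituted alkene activated by a single ester. A slow, hot cycloaddition with uncertain trans/cis fusion is to be expected.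
- Stereocontrol: facial and absolute control rest on the single C8 methyl centre of A4, which needs an asymmetric synthesis and is later overwritten.
- What remains: A3 has an unfunctionalised CH2 at C9, the hardest centre of the target, plus a C1=C2 alkene and an ester to reduce. The sequence after it would be longer than the thirteen steps that follow 11.
- Comparison: the chosen plan gives up the two-ring step but takes ring B, C5 and a C7–C9 enone from carvone and sets C10 by a simple alkylation.

Alternative 3: The C4–C5 bond is cut. Anodic oxidation of the methyl enol ether of A6 (C18=C4) should give a radical cation that is captured by the γ-carbon (C5) of the allylsilane, closing ring A and giving A5 with C18 as a dimethyl acetal and a vinyl group (C6=C7) on C5.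
- Merits: umpolung without a stoichiometric metal, and C18 arrives oxidised and distinct from C19, as in the chosen plan. In electron economy the anodic step is the better reaction.
- Weak points: the bond joins a carbon that becomes quaternary (C4) to a carbon (C5) flanked by the quaternary C10. Two stereocentres are created at once with only C10 to steer them. The quaternary C10 of A6 has no chiral-pool source.
- What remains: A5 is monocyclic. All of ring B with C8, C9, C17 and the chain must still be built from the vinyl group and the C9 oxymethyl group, whereas 11 already holds ring B with an enone in place. In what it leaves to be done this is clearly the longer road.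

Key step: step 6

## Route

Step 1
Reactants: 1 phenyl vinyl sulfone
Product: 2 2-(phenylsulfonyl)prop-2-en-1-ol
Conditions: CH2O (37% aq.), DABCO (0.5 equiv), THF, rt
Reagents that add atoms: formaldehyde, C=O
Why: Morita–Baylis–Hillman hydroxymethylation: DABCO adds to the vinyl sulfone, the α-sulfonyl carbanion captures formaldehyde and the amine is expelled; vinyl sulfones are established partners for aldehydes in this reaction.

Step 2
Reactants: 2 2-(phenylsulfonyl)prop-2-en-1-ol
Product: 3 3-bromo-2-(phenylsulfonyl)prop-1-ene
Conditions: PBr3 (0.4 equiv), Et2O, 0 °C → rt
Reagents that add atoms: phosphorus tribromide, BrP(Br)Br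
Why: Standard conversion of a primary allylic alcohol into the bromide; direct and allylic substitution give the same product because the allyl unit is symmetric about the sulfonyl-bearing carbon.

Step 3
Reactants: 4 (S)-(+)-carvone
Product: 6 trans-6-methylcarvone [(5S,6R)-2,6-dimethyl-5-(prop-1-en-2-yl)cyclohex-2-en-1-one; expected major epimer], via carvone lithium dienolate 5 (not isolated)
Conditions: LiN(iPr)2 (1.05 equiv), THF, −78 °C; MeI, −78 → 0 °C
Reagents that add atoms: iodomethane, CI
Why: Kinetic α′-deprotonation gives the cross-conjugated enolate, which is C-methylated at the future C10 (enolate alkylation); the configuration of the new centre is irrelevant because it is made planar again in step 4.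

Step 4
Reactants: 6 trans-6-methylcarvone; 3 3-bromo-2-(phenylsulfonyl)prop-1-ene
Product: 8 6-methyl-6-[2-(phenylsulfonyl)prop-2-en-1-yl]carvone [2,6-dimethyl-6-[2-(phenylsulfonyl)prop-2-en-1-yl]-5-(prop-1-en-2-yl)cyclohex-2-en-1-one; sulfonylallyl arm trans to the isopropenyl group; C20 methyl cis to it], via lithium enolate 7 (not isolated)
Conditions: LiN(iPr)2 (1.1 equiv), THF, −78 → −10 °C; then 3, DMPU, −78 → −20 °C
Reagents that add atoms: none
Why: Enolate alkylation by addition–elimination on the sulfonylallyl bromide; the electrophile approaches the planar enolate anti to the adjacent isopropenyl group on C5, which sets C10 with the C20 methyl cis and the new arm trans to the C5 substituent, the usual outcome of a second alkylation of 6-alkylcarvones.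

Step 5
Reactants: 8 6-methyl-6-[2-(phenylsulfonyl)prop-2-en-1-yl]carvone
Product: 9 epoxide of the isopropenyl group of 8 [5-(2-methyloxiran-2-yl) compound; both epimers at the oxirane carbon C4]
Conditions: mCPBA (1.05 equiv), NaHCO3, CH2Cl2, 0 °C
Reagents that add atoms: 3-chloroperoxybenzoic acid, OOC(=O)c1cccc(Cl)c1
Why: Prilezhaev epoxidation, selective for the only electron-rich alkene (enone and vinyl sulfone alkenes are electron-poor), as with carvone itself; no facial control is needed because C4 is made planar in step 6.

Step 6
Reactants: 9 epoxide of the isopropenyl group of 8 (both C4 epimers)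
Product: 11 hydroxy sulfone enone [5-(hydroxymethyl)-2,5,8a-trimethyl-7-(phenylsulfonyl)-4a,5,6,7,8,8a-hexahydronaphthalen-1(4H)-one; trans-fused; C19 methyl axial, syn to C20; C18 hydroxymethyl equatorial; sulfone equatorial], via titanoxy C4 radical 10 (not isolated)
Conditions: Cp2TiCl2 (0.2 equiv), Mn dust (2 equiv), 2,4,6-collidine·HCl (2.5 equiv), THF, rt, slow addition of 9
Reagents that add atoms: none
Why: Mn reduces Cp2TiCl2 to Cp2TiCl (trivalent titanium), which transfers one electron to either epimer of 9 and breaks the C4–O bond, leaving O18 on tetravalent titanium and a tertiary radical at C4 (10) that has lost the epoxide configuration, so both epimers converge. This nucleophilic radical adds to the unsubstituted terminus C3 of the vinyl sulfone and closes ring A in a 6-endo-trig mode; the α-sulfonyl radical is reduced by a second Cp2TiCl and protonated by collidinium chloride, which also frees the alcohol and returns Cp2TiCl2. The closest known reaction type is the Cp2TiCl-mediated reductive opening of 2,2-disubstituted epoxides with radical cyclisation onto acrylate-type acceptors, which has been run on epoxides of the carvone isopropenyl group. C4 is the only lasting new stereocentre and is controlled by C10: in the chair transition state the bulky titanium-bound oxymethyl group takes the equatorial position and the methyl the axial one, syn to C20. C2 is formed by protonation (equatorial sulfone expected) and is erased in step 10. The step needs 6-endo over 5-exo closure, secured by the sulfonyl group on the internal carbon (polarity match, stabilised α-sulfonyl radical, and a disubstituted carbon as the 5-exo site). It also needs chemoselectivity over the enone, which the C4 radical cannot reach through a ring of workable size. The trans ring fusion is fixed beforehand by the trans relation of the C5 and C10 arms.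

Step 7
Reactants: 11 hydroxy sulfone enone
Product: 12 18-O-tert-butyldimethylsilyl ether of 11
Conditions: TBSCl, imidazole, DMF, rt
Reagents that add atoms: tert-butyldimethylsilyl chloride, CC(C)(C)[Si](C)(C)Cl
Why: Silylation of the only hydroxyl; the primary silyl ether withstands base, hydrazine, hydride, the hot orthoester step and the Grignard coupling of steps 8–15.

Step 8
Reactants: 12 18-O-tert-butyldimethylsilyl ether of 11
Product: 13 7,8-epoxy-9-ketone (epoxide oxygen anti to C20; 2-sulfone and 18-OTBS unchanged)
Conditions: H2O2 (30% aq.), NaOH (aq.), MeOH, 0 °C → rt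
Reagents that add atoms: hydrogen peroxide, OO
Why: Weitz–Scheffer epoxidation: hydroperoxide adds to C7 axially on the face anti to the C20 methyl and the enolate closes the ring on the same face, as in the standard epoxidation of carvone; this sets the C7–O configuration.

Step 9
Reactants: 13 7,8-epoxy-9-ketone
Product: 15 7-hydroxy-8(9)-ene sulfone (7-OH axial, anti to C20; C8(CH3)=C9H; 2-sulfone; 18-OTBS), via epoxy hydrazone 14 (not isolated)
Conditions: N2H4·H2O, AcOH (cat.), MeOH, 0 °C → rt
Reagents that add atoms: none
Why: Wharton transposition: the hydrazone opens the epoxide to a vinyl diazene that loses N2, giving the transposed allylic alcohol; the C7–O bond is never broken, so the hydroxyl stays anti to C20.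

Step 10
Reactants: 15 7-hydroxy-8(9)-ene sulfone
Product: 16 desulfonylated allylic alcohol (18-OTBS; 7-OH axial, anti to C20; C8(CH3)=C9H; C2 now CH2)
Conditions: Na(Hg) (6%), Na2HPO4, MeOH/THF, −20 → 0 °C
Reagents that add atoms: none
Why: Reductive desulfonylation of an unactivated secondary alkyl phenyl sulfone with buffered Na(Hg); the allylic alcohol, alkene and silyl ether are inert, and the C2 stereocentre disappears.

Step 11
Reactants: 16 desulfonylated allylic alcohol
Product: 18 ethyl ester (C9 carries an axial CH2CO2Et anti to C20; C7=C8; 18-OTBS), via mixed ketene acetal 17 (not isolated)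
Conditions: MeC(OEt)3, EtCO2H (cat.), xylene, 140 °C (EtOH distilled off)
Reagents that add atoms: triethyl orthoacetate, CC(OCC)(OCC)OCC
Why: Johnson–Claisen rearrangement: the ketene acetal on the pseudoaxial O7 undergoes a suprafacial [3,3] shift that forms C9–C11 on the same face as the C7–O bond, anti to C20, so the chain is set axial at C9 and the alkene moves to C7=C8.

Step 12
Reactants: 18 ethyl ester
Product: 19 primary alcohol (C9 axial CH2CH2OH; C7=C8; 18-OTBS)
Conditions: LiAlH4, THF, 0 °C
Reagents that add atoms: none
Why: Hydride reduction of the ester to the C12 alcohol; no stereocentre is touched.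

Step 13
Reactants: 19 primary alcohol
Product: 20 C12 tosylate
Conditions: TsCl, Et3N, DMAP (cat.), CH2Cl2, 0 °C → rt
Reagents that add atoms: 4-toluenesulfonyl chloride, Cc1ccc(cc1)S(=O)(=O)Cl
Why: Sulfonylation of the only free hydroxyl; the tosylate is a non-participating mask in step 14 and the leaving group in step 15.

Step 14
Reactants: 20 C12 tosylate
Product: 22 8-hydroxy tosylate (8-OH axial, syn to C20; C17 methyl equatorial; C7 now CH2), via C7 organomercurial 21 (not isolated)
Conditions: Hg(OAc)2, THF/H2O (1:1), rt; then NaBH4, NaOH (aq.), 0 °C
Reagents that add atoms: water, O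
Why: Oxymercuration–demercuration: water opens the mercurinium ion at the tertiary C8 (Markovnikov) anti and axially through a chair (diaxial rule, Hg axial on C7), which puts the hydroxyl axial on the C20 face, anti to the C9 chain; here regiochemical and stereoelectronic preferences reinforce each other. NaBH4 then replaces Hg by H at C7, which is not a stereocentre.

Step 15
Reactants: 22 8-hydroxy tosylate
Product: 23 diene silyl ether (18-O-TBS ether of 8-hydroxylabda-13(16),14-diene with the C9 chain axial)
Conditions: CH2=CH–C(MgCl)=CH2 (3 equiv; from 2-chlorobuta-1,3-diene and Mg in THF), Li2CuCl4 (5 mol %), THF, −20 °C → rt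
Reagents that add atoms: buta-1,3-dien-2-ylmagnesium chloride, C=CC(=C)[Mg]Cl
Why: Copper-catalysed cross-coupling of a primary tosylate with an alkenyl Grignard reagent, the reaction by which 2-alkylbuta-1,3-dienes are made from this Grignard reagent; the C8 alkoxide formed by the first equivalent cannot displace the tosylate because O8 and C11 are trans-diaxial.

Step 16
Reactants: 23 diene silyl ether
Product: 24 diol (8-hydroxylabda-13(16),14-dien-18-ol; same ring configuration)
Conditions: Bu4NF, THF, rt
Reagents that add atoms: none
Why: Fluoride cleavage of the primary silyl ether; diene and tertiary alcohol are untouched.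

Step 17
Reactants: 24 diol; 25 bis(2,2,2-trifluoroethyl)phosphonoacetic acid
Product: 26 18-O-[bis(2,2,2-trifluoroethoxy)phosphorylacetyl] ester of 24
Conditions: EDC·HCl, DMAP (cat.), CH2Cl2, 0 °C → rt
Reagents that add atoms: none
Why: Steglich-type carbodiimide esterification; only the primary O18 is acylated, the axial tertiary O8 being far less reactive.

Step 18
Reactants: 26 18-O-phosphonoacetate; 27 4-(tert-butyldimethylsilyloxy)benzaldehyde
Product: 29 18-O-[(Z)-4-(tert-butyldimethylsilyloxy)cinnamoyl] ester of 24, via potassium phosphonate carbanion 28 (not isolated)
Conditions: KN(SiMe3)2 (1.05 equiv), 18-crown-6, THF, −78 °C; then 27, −78 °C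
Reagents that add atoms: none
Why: Still–Gennari olefination: the trifluoroethyl phosphonate under dissociating conditions makes the addition irreversible and the elimination fast, so the Z-enoate forms under kinetic control; aromatic aldehydes are among the best substrates, and the tertiary alcohol is not deprotonated by one equivalent of base.

Step 19
Reactants: 29 18-O-[(Z)-4-(tert-butyldimethylsilyloxy)cinnamoyl] ester
Product: 30 8-hydroxylabda-13(16),14-dien-18-yl (Z)-4-hydroxycinnamate (target; configuration as in its SMILES)
Conditions: Bu4NF, AcOH, THF, 0 °C, dark
Reagents that add atoms: none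
Why: Buffered fluoride cleaves the aryl silyl ether at low temperature; acetic acid keeps the phenoxide concentration low and light is excluded so that the Z-alkene should not isomerise.

## Compound list

1 | phenyl vinyl sulfone | C=CS(=O)(=O)c1ccccc1 | starting material
2 | 2-(phenylsulfonyl)prop-2-en-1-ol | C=C(CO)S(=O)(=O)c1ccccc1 | intermediate
3 | 3-bromo-2-(phenylsulfonyl)prop-1-ene | C=C(CBr)S(=O)(=O)c1ccccc1 | intermediate
4 | (S)-(+)-carvone | CC1=CC[C@@H](CC1=O)C(C)=C | starting material
5 | carvone lithium dienolate | CC1=CC[C@@H](C=C1O[Li])C(C)=C | intermediate (not isolated)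
6 | trans-6-methylcarvone, (5S,6R) | CC1=CC[C@H](C(C)=C)[C@@H](C)C1=O | intermediate
7 | lithium enolate of 6 | CC1=CC[C@H](C(C)=C)C(C)=C1O[Li] | intermediate (not isolated)
8 | 6-methyl-6-[2-(phenylsulfonyl)prop-2-en-1-yl]carvone (arm trans to isopropenyl) | CC1=CC[C@H](C(C)=C)[C@@](C)(CC(=C)S(=O)(=O)c2ccccc2)C1=O | intermediate
9 | isopropenyl epoxide of 8 (both C4 epimers) | CC1=CC[C@H](C2(C)CO2)[C@@](C)(CC(=C)S(=O)(=O)c2ccccc2)C1=O | intermediate
10 | titanoxy C4 radical | CC1=CC[C@H]([C](C)CO[Ti](Cl)(C2C=CC=C2)C3C=CC=C3)[C@@](C)(CC(=C)S(=O)(=O)c4ccccc4)C1=O | intermediate (not isolated)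
11 | hydroxy sulfone enone (ring A closed; 18-OH, 2-SO2Ph equatorial, 9-oxo-7-ene) | C[C@@]12C[C@H](S(=O)(=O)c3ccccc3)C[C@](C)(CO)[C@H]1CC=C(C)C2=O | intermediate
12 | 18-O-TBS ether of 11 | C[C@@]12C[C@H](S(=O)(=O)c3ccccc3)C[C@](C)(CO[Si](C)(C)C(C)(C)C)[C@H]1CC=C(C)C2=O | intermediate
13 | 7,8-epoxy-9-ketone (oxygen anti to C20) | C[C@@]12C[C@H](S(=O)(=O)c3ccccc3)C[C@](C)(CO[Si](C)(C)C(C)(C)C)[C@H]1C[C@@H]4O[C@]4(C)C2=O | intermediate
14 | epoxy hydrazone of 13 | C[C@@]12C[C@H](S(=O)(=O)c3ccccc3)C[C@](C)(CO[Si](C)(C)C(C)(C)C)[C@H]1C[C@@H]4O[C@]4(C)C2=NN | intermediate (not isolated)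
15 | 7-hydroxy-8(9)-ene sulfone | C[C@@]12C[C@H](S(=O)(=O)c3ccccc3)C[C@](C)(CO[Si](C)(C)C(C)(C)C)[C@H]1C[C@H](O)C(C)=C2 | intermediate
16 | desulfonylated allylic alcohol (7-OH anti to C20, 8(9)-ene) | C[C@@]12CCC[C@](C)(CO[Si](C)(C)C(C)(C)C)[C@H]1C[C@H](O)C(C)=C2 | intermediate
17 | mixed ketene acetal on O7 | C[C@@]12CCC[C@](C)(CO[Si](C)(C)C(C)(C)C)[C@H]1C[C@H](OC(=C)OCC)C(C)=C2 | intermediate (not isolated)
18 | ethyl ester (C9 axial CH2CO2Et, 7-ene) | C[C@@]12CCC[C@](C)(CO[Si](C)(C)C(C)(C)C)[C@H]1CC=C(C)[C@@H]2CC(=O)OCC | intermediate
19 | C12 primary alcohol | C[C@@]12CCC[C@](C)(CO[Si](C)(C)C(C)(C)C)[C@H]1CC=C(C)[C@@H]2CCO | intermediate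
20 | C12 tosylate | C[C@@]12CCC[C@](C)(CO[Si](C)(C)C(C)(C)C)[C@H]1CC=C(C)[C@@H]2CCOS(=O)(=O)c3ccc(C)cc3 | intermediate
21 | C7 organomercurial (7-HgOAc axial, 8-OH axial) | C[C@@]12CCC[C@](C)(CO[Si](C)(C)C(C)(C)C)[C@H]1C[C@H]([Hg]OC(C)=O)[C@@](C)(O)[C@@H]2CCOS(=O)(=O)c3ccc(C)cc3 | intermediate (not isolated)
22 | 8-hydroxy tosylate | C[C@@]12CCC[C@](C)(CO[Si](C)(C)C(C)(C)C)[C@H]1CC[C@@](C)(O)[C@@H]2CCOS(=O)(=O)c3ccc(C)cc3 | intermediate
23 | diene silyl ether | C[C@@]12CCC[C@](C)(CO[Si](C)(C)C(C)(C)C)[C@H]1CC[C@@](C)(O)[C@@H]2CCC(=C)C=C | intermediate
24 | 8,18-diol | C[C@@]12CCC[C@](C)(CO)[C@H]1CC[C@@](C)(O)[C@@H]2CCC(=C)C=C | intermediate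
25 | bis(2,2,2-trifluoroethyl)phosphonoacetic acid | OC(=O)CP(=O)(OCC(F)(F)F)OCC(F)(F)F | starting material
26 | 18-O-phosphonoacetate of 24 | C[C@@]12CCC[C@](C)(COC(=O)CP(=O)(OCC(F)(F)F)OCC(F)(F)F)[C@H]1CC[C@@](C)(O)[C@@H]2CCC(=C)C=C | intermediate
27 | 4-(tert-butyldimethylsilyloxy)benzaldehyde | O=Cc1ccc(O[Si](C)(C)C(C)(C)C)cc1 | starting material
28 | potassium phosphonate carbanion of 26 | C[C@@]12CCC[C@](C)(COC(=O)[CH-]P(=O)(OCC(F)(F)F)OCC(F)(F)F)[C@H]1CC[C@@](C)(O)[C@@H]2CCC(=C)C=C.[K+] | intermediate (not isolated)
29 | 18-O-[(Z)-4-(TBS-oxy)cinnamoyl] ester | C[C@@]12CCC[C@](C)(COC(=O)/C=C\c3ccc(O[Si](C)(C)C(C)(C)C)cc3)[C@H]1CC[C@@](C)(O)[C@@H]2CCC(=C)C=C | intermediate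
30 | 8-hydroxylabda-13(16),14-dien-18-yl (Z)-4-hydroxycinnamate | C=CC(=C)CC[C@@H]1[C@]2(C)CCC[C@](C)(COC(=O)/C=C\c3ccc(O)cc3)[C@H]2CC[C@@]1(C)O | target

## Step count and least certain steps

Total: 19 steps. Longest linear sequence: 18 steps (from 1 through steps 1, 2 and 4–19); from carvone 4 it is 17 steps (3–19).

Step 6 (key step). Three things may go wrong. C4 diastereocontrol may be lost if the titanium-bound oxymethyl and the methyl group are not differentiated strongly enough in the chair transition state. The C4 radical may be quenched before the 6-endo closure, by a second reduction followed by β-hydride elimination to an allylic alcohol or by hydrogen abstraction. The enone may be reduced by single-electron transfer if the titanium loading has to be raised. The fallback sets out from 8 and comes back at 12. Allylic oxidation of the isopropenyl methyl of 8 (SeO2 cat., tBuOOH, CH2Cl2) should give the 18-hydroxy analogue of 8, F1. Silylation (TBSCl, imidazole) gives its silyl ether F2. Hydrogen-atom transfer from an iron hydride (Fe(acac)3, PhSiH3, EtOH, 60 °C) to the terminal CH2 then generates the same C4 radical without any epoxide or titanium, now carrying a bulkier silyloxymethyl group, and a Giese-type 6-endo addition to the vinyl sulfone closes ring A to give 12 directly.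

Step 14. Facial control may erode, with water reaching C8 from the chain side through a non-chair pathway, or mercuration of the hindered trisubstituted alkene may be so slow that side reactions compete. The fallback sets out from 18 and comes back at 22. Epoxidation of 18 with mCPBA should occur anti to the pseudoaxial C9 chain and give the 7,8-epoxide with oxygen syn to C20, F3. LiAlH4 opens it diaxially at C7 and reduces the ester in the same operation to the 8,12-diol F4. Tosylation of the primary hydroxyl alone then returns to 22. Here the configuration rests on steric approach and not on the opening of a cation, so the two methods would fail for different reasons.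

Step 9. Hydrazone formation at a ketone flanked by two fully substituted carbons may be too slow, leaving hydrazine to attack the epoxide instead. The fallback sets out from 13 and comes back at 15. NaBH4 reduces the ketone to the epoxy alcohol F5 (C9 configuration immaterial). 1,1′-Thiocarbonyldiimidazole converts it into the O-thiocarbonylimidazolide F6. Bu3SnH/AIBN in hot toluene then generates the C9 radical, which opens the epoxide at the C8–O bond; the resulting O7 radical takes hydrogen from the stannane to give 15, a radical counterpart of the Wharton reaction.

Step 11. Acid-catalysed ionisation or dehydration of the allylic alcohol at 140 °C, or a sluggish rearrangement next to the quaternary C10, may lower the efficiency. The fallback sets out from 16 and comes back at 19. Acetylation (Ac2O, pyridine, DMAP) gives the allylic acetate F7. An Ireland–Claisen rearrangement (LiN(iPr)2, TMSCl, THF, −78 → 60 °C, then aqueous work-up) of its silyl ketene acetal gives the carboxylic acid F8 with the same suprafacial transfer to C9, and LiAlH4 reduces it to 19.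

Step 15. The dienyl Grignard reagent may oligomerise or couple with itself, and reduction or elimination of the tosylate may compete. The fallback sets out from 22 and comes back at 23. Displacement with LiC≡CH·H2NCH2CH2NH2 in DMSO gives the terminal alkyne F9, and enyne cross-metathesis with ethylene over the second-generation Grubbs catalyst (CH2Cl2, rt) gives 23.

## Further compounds

F1 | step 6 | 18-hydroxy analogue of 8 [5-(3-hydroxyprop-1-en-2-yl) compound] | CC1=CC[C@H](C(=C)CO)[C@@](C)(CC(=C)S(=O)(=O)c2ccccc2)C1=O
F2 | step 6 | tert-butyldimethylsilyl ether of F1 | CC1=CC[C@H](C(=C)CO[Si](C)(C)C(C)(C)C)[C@@](C)(CC(=C)S(=O)(=O)c2ccccc2)C1=O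
F3 | step 14 | 7,8-epoxide of 18 (oxygen syn to C20) | C[C@@]12CCC[C@](C)(CO[Si](C)(C)C(C)(C)C)[C@H]1C[C@H]4O[C@@]4(C)[C@@H]2CC(=O)OCC
F4 | step 14 | 18-O-TBS 8,12-diol | C[C@@]12CCC[C@](C)(CO[Si](C)(C)C(C)(C)C)[C@H]1CC[C@@](C)(O)[C@@H]2CCO
F5 | step 9 | 7,8-epoxy-9-alcohol from 13 (C9 epimers) | C[C@@]12C[C@H](S(=O)(=O)c3ccccc3)C[C@](C)(CO[Si](C)(C)C(C)(C)C)[C@H]1C[C@@H]4O[C@]4(C)C2O
F6 | step 9 | O9-thiocarbonylimidazolide of F5 | C[C@@]12C[C@H](S(=O)(=O)c3ccccc3)C[C@](C)(CO[Si](C)(C)C(C)(C)C)[C@H]1C[C@@H]4O[C@]4(C)C2OC(=S)n5ccnc5
F7 | step 11 | O7-acetate of 16 | C[C@@]12CCC[C@](C)(CO[Si](C)(C)C(C)(C)C)[C@H]1C[C@H](OC(C)=O)C(C)=C2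
F8 | step 11 | C12 carboxylic acid (acid corresponding to ester 18) | C[C@@]12CCC[C@](C)(CO[Si](C)(C)C(C)(C)C)[C@H]1CC=C(C)[C@@H]2CC(=O)O
F9 | step 15 | terminal alkyne (C12–C13≡C14; 8-OH; 18-OTBS) | C[C@@]12CCC[C@](C)(CO[Si](C)(C)C(C)(C)C)[C@H]1CC[C@@](C)(O)[C@@H]2CCC#C
A1 | alternative 1 | diene with C18 silyl ether (identical with 23) | C=CC(=C)CC[C@@H]1[C@]2(C)CCC[C@](C)(CO[Si](C)(C)C(C)(C)C)[C@H]2CC[C@@]1(C)O
A2 | alternative 1 | terminal alkyne precursor | C#CCC[C@@H]1[C@]2(C)CCC[C@](C)(CO[Si](C)(C)C(C)(C)C)[C@H]2CC[C@@]1(C)O
A3 | alternative 2 | trans-fused octalin ester with C7 dioxolane | C[C@@]12C=CC[C@](C)(C(=O)OC)[C@H]1CC3(OCCO3)[C@H](C)C2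
A4 | alternative 2 | methyl (2E,8E)-5,5-(ethylenedioxy)-2,6,8-trimethylundeca-2,8,10-trienoate | COC(=O)/C(C)=C/CC1(OCCO1)[C@H](C)C/C(C)=C/C=C
A5 | alternative 3 | ring A with C4 dimethyl acetal, C5 vinyl and C10 oxymethyl | C[C@@]1(CO[Si](C)(C)C(C)(C)C)CCC[C@](C)(C(OC)OC)[C@H]1C=C
A6 | alternative 3 | methyl enol ether–allylsilane precursor (enol ether geometry immaterial) | C[C@@](CO[Si](C)(C)C(C)(C)C)(CCCC(C)=COC)/C=C/C[Si](C)(C)C
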